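In a one-step world every partner molecule finds a substrate and becomes product, so I first counted the partner as the limiting reagent. The flask charged partner equal to 60.0% of both substrates together, which promised that conversion and, with the mirror products level, 30.0% of left-handed product.

| flask | left-handed substrate | right-handed substrate | partner | remark | time |
|---|---|---|---|---|---|
| oak | 0.25 M | 0.25 M | 0.60 equiv | run made earlier |  |
| birch | 0.25 M | 0.25 M | 0.90 equiv | run made earlier |  |
| larch | 0.50 M | 0.50 M | 1.2 equiv | run made earlier |  |
| flask | 0.25 M | 0.25 M | 1.20 equiv |  | 15 h |

| run | time / h | left-handed substrate / % | left-handed product / % |
|---|---|---|---|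
| oak | 1.00 | 37.2 | 11.2 |
| oak | 3.00 | 35.8 | 10.8 |
| oak | 6.00 | 35.1 | 11.5 |
| oak | 10.0 | 38.1 | 10.8 |
| birch | 0.667 | 34.2 | 12.1 |
| birch | 1.50 | 32.4 | 14.4 |
| birch | 4.00 | 30.7 | 16.0 |
| birch | 10.0 | 31.3 | 16.4 |
| larch | 2.50 | 22.1 | 27.1 |
| larch | 5.00 | 21.4 | 25.7 |
| larch | 6.00 | 21.3 | 24.8 |
| larch | 10.0 | 23.2 | 26.3 |

(readings scatter by 1 percentage point)

- partner is single-handed; left-handed substrate and right-handed substrate are mirror images of each other, charged as a racemate, each of them at the stated concentration
- the numbers in the tables scatter with a standard deviation of 1 percentage point
- the reaction counts as stopped when no species that holds the left-handed substrate and right-handed substrate together changes by six tenths of a point or more over the second half of the time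
- the handed part of partner does not stay in what it makes, so the products of the two hands are mirror images too

1. why nothing more happens at 15 h, or that something still does (all of the left-handed substrate has reacted / forward and back rates have come level / it is still moving / the partner has run out first)
2. conversion of left-handed substrate and right-handed substrate together at 15 h
3. amount of left-handed product at 15 h, in percent of the left-handed substrate and right-handed substrate together charged

The runs broke that count. Taking the two mirror products as level, the partner that ended as product read 73.8% of the charge in oak and 72.0% in birch, but 86.6% in larch. So I followed one partner molecule to a fork: a substrate catches it, or it is lost some other way. The ratio of lost to caught partner read 0.355 in oak and 0.155 in larch, but larch differs from oak in two settings, the substrate concentration by a factor of 2.00 and the equivalents of partner by a factor of 2.00, so I could not lay that difference on either one. The flask has the substrate concentration of oak and birch, though more equivalents of partner than either, and those two readings stood close, so I carried their mean, 72.9%, as my capture share at that substrate concentration, the fraction of charged partner that ends as product. That gave the flask a conversion of 43.8% and 21.9% of left-handed product, and I expected the flask to stop with its partner used up.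

The forecast said forward and back rates have come level, reading that “Every run stops changing early, well short of using up the partner”. It gave a conversion of 44% (40% to 48%) and 20% of left-handed product (18% to 22%).

The flask gave: the partner has run out first, with 0% of the partner and 51% of the left-handed substrate left, a conversion of 42.1% and 21.1% of left-handed product.

    partner + right-handed substrate → right-handed product (k = 6.20 × 10⁻⁴ M⁻¹ s⁻¹)
    partner + left-handed substrate → left-handed product (k = 9.90 × 10⁻⁴ M⁻¹ s⁻¹)
    left-handed product ⇌ right-handed product (k = 5.20 × 10⁻⁵ s⁻¹)
    partner → decomposed reagent (k = 1.30 × 10⁻⁴ s⁻¹)
    partner → decomposition product (k = 5.20 × 10⁻⁸ s⁻¹)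

At the charge, the two substrates together took partner at 1.45 h⁻¹, faster than the 0.468 h⁻¹ at which partner became decomposed reagent. In the flask 29.8% of the partner went that way, and the capture share came to 70.1%, beside my 72.9%.

For the neighbour flask with 0.300 equiv of partner, the capture share gives a conversion of 10.9% and 5.47% of left-handed product. The computed flask gave 11.2% and 5.59%.

The data were computed for an exercise, and the scatter is random.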